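The C9–C11 bond of the seven-membered ring C is the disconnection on which the route rests. The feature used is that C11 on quaternary C9 and the oxygen on C7 sit 1,3 to each other across ring B, with C8 between them, so a C7 allylic ester on a C8=C9 alkene can deliver C11 to C9. In one operation the tert-butyl furyl β-keto ester of 26 gives an acylketene, the C7α hydroxyl traps it as an eleven-membered lactone, and Carroll rearrangement with loss of CO2 forms C9–C11, closes ring C and sets C9. Precursor 26 is the ring A/ring B/lactone core with the C7α hydroxyl, C8=C9 alkene, silylated C10 hydroxyl and the furyl keto ester on C1.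

Key step: step 17

Remark: clerodane numbering is used (ring A = C1–C5, C10; ring B = C5–C10; C17 on C8, C20 on C9, C19 on C5, C18 the lactone carbonyl, C11/C12 the methylene and ketone of ring C); β is the face of C19, C20 and the C10 oxygen, α the opposite face.

Step 1
Reactants: 1 (R)-carvone
Product: 2 (5R)-1,2-dimethyl-5-(prop-1-en-2-yl)cyclohex-2-en-1-ol (mixture of C1 epimers)
Conditions: MeLi, Et2O, −78 °C; H2O
Reagents that add atoms: methyllithium, [Li]C
Why: 1,2-addition of the hard organolithium to the enone carbonyl introduces C20; the carbinol configuration is irrelevant because this carbon becomes sp2 in step 2.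

Step 2
Reactants: 2 tertiary allylic alcohol
Product: 3 (5S)-2,3-dimethyl-5-(prop-1-en-2-yl)cyclohex-2-en-1-one (C7 ketone of ring B)
Conditions: [C5H5NH][CrO3Cl] (pyridinium chlorochromate), SiO2, CH2Cl2, rt
Reagents that add atoms: pyridinium chlorochromate, [O-][Cr](=O)(=O)Cl.c1cc[nH+]cc1
Why: Babler–Dauben oxidative 1,3-transposition, in which the chromate ester of the tertiary allylic alcohol undergoes a [3,3] shift and is oxidised, places the carbonyl on C7 and leaves the 8,9-dimethyl alkene.

Step 3
Reactants: 3 enone
Product: 4 (1S,5S)-2,3-dimethyl-5-(prop-1-en-2-yl)cyclohex-2-en-1-ol (7α-hydroxyl cis to the isopropenyl group)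
Conditions: NaBH4, CeCl3·7H2O, MeOH, −20 °C
Reagents that add atoms: none
Why: Luche 1,2-reduction delivers hydride axially to the half-chair with equatorial isopropenyl, so the new C7 hydroxyl should end cis to that group, as in the reduction of carvone itself.

Step 4
Reactants: 4 allylic alcohol
Product: 5 7α-triethylsilyl ether of 4
Conditions: Et3SiCl, imidazole, DMF, 0 °C
Reagents that add atoms: chlorotriethylsilane, CC[Si](Cl)(CC)CC
Why: Standard silylation of a secondary allylic alcohol.

Step 5
Reactants: 5 silyl ether
Product: 6 2,3-dimethyl-6-(prop-1-en-2-yl)-4-(triethylsilyloxy)cyclohex-2-en-1-one (ring B enone; C10 ketone; 7α-silyloxy cis to isopropenyl)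
Conditions: CrO3, 3,5-dimethylpyrazole, CH2Cl2, −20 °C
Reagents that add atoms: chromium trioxide, O=[Cr](=O)=O
Why: Allylic C–H oxidation with the CrO3·3,5-dimethylpyrazole complex should convert the ring methylene C10 next to the tetrasubstituted alkene into the enone carbonyl, the methyl groups (primary) and the shielded, silyloxy-bearing C7–H being less reactive.

Step 6
Reactants: 6 ring B enone
Product: 8 6-(hydroxymethyl)-2,3-dimethyl-6-(prop-1-en-2-yl)-4-(triethylsilyloxy)cyclohex-2-en-1-one (C19 hydroxymethyl β on C5; trans to the 7α-silyloxy group), via lithium enolate 7 (not isolated)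
Conditions: LiN(i-Pr)2, THF, −78 °C; CH2O (g), −78 → −40 °C
Reagents that add atoms: formaldehyde, C=O
Why: Kinetic deprotonation at the only α-position (C5) and aldol addition to formaldehyde should occur anti to the pseudoaxial 7α-silyloxy group, which places C19 on the β face and replaces the original carvone centre by the quaternary C5.

Step 7
Reactants: 8 hydroxymethyl ketone
Product: 9 C18/C19 diol (isopropenyl methyl of 8 oxidised to CH2OH)
Conditions: SeO2 (cat.), t-BuOOH, CH2Cl2, rt
Reagents that add atoms: tert-butyl hydroperoxide, CC(C)(C)OO (oxygen relayed by catalytic SeO2, O=[Se]=O)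
Why: Riley allylic hydroxylation (ene reaction then [2,3] shift) should oxidise the methyl of the 1,1-disubstituted alkene, its only allylic C–H, while the enone alkene is electron-poor and C10 has no α-hydrogen.

Step 8
Reactants: 9 diol
Product: 10 tris(triethylsilyl) ether ketone (silyl ethers on C7; C18; C19)
Conditions: Et3SiCl, imidazole, DMAP (cat.), CH2Cl2, 0 °C
Reagents that add atoms: chlorotriethylsilane, CC[Si](Cl)(CC)CC
Why: Standard silylation of the two primary alcohols (any C7 ether lost in step 7 is restored here).

Step 9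
Reactants: 10 tris(triethylsilyl) ether ketone; 11 methyl 2-methylfuran-3-carboxylate
Product: 14 spiro δ-lactone (6,7-dihydro-4H-furo[3,2-c]pyran-4-one spiro-fused at its C6 to C10 of ring B; lactone oxygen β; C1 methylene α), via methyl 2-(lithiomethyl)furan-3-carboxylate 12 (not isolated), via lithium alkoxide adduct 13 (not isolated)
Conditions: 11, LiN(i-Pr)2, THF, −78 °C; then 10, −78 → 0 °C
Reagents that add atoms: none
Why: Lateral lithiation of the toluate-type furan ester gives a dienolate that adds 1,2 to the non-enolisable C10 ketone (the β-carbon is fully substituted) and the tertiary alkoxide closes the δ-lactone; attack should come from the α face, anti to the axial β-CH2OSiEt3 group on C5, which sets C10.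

Step 10
Reactants: 14 spiro δ-lactone
Product: 16 C1-allyl lactone (allyl on C1 cis to C9 across the lactone ring; trans to C5), via lithium dienolate 15 (not isolated)
Conditions: LiN(i-Pr)2, THF–DMPU, −78 °C; allyl bromide
Reagents that add atoms: allyl bromide, C=CCBr
Why: Alkylation of the extended lactone enolate at the furfuryl carbon C1 should take place on the face of sp2 C9, away from the quaternary C5 on the adjacent spiro carbon, which sets C1 with the configuration needed for the cis A/B junction.

Step 11
Reactants: 16 C1-allyl lactone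
Product: 17 tetracyclic lactone with ring A closed (C3=C4 alkene; cis A/B junction; C18 and C19 as CH2OSiEt3)
Conditions: second-generation Grubbs catalyst (5 mol %), PhMe, 80 °C
Reagents that add atoms: none
Why: Ring-closing metathesis between the terminal allyl alkene and the 1,1-disubstituted alkene on C5 closes the six-membered ring A as the trisubstituted C3=C4 alkene with loss of ethylene.

Step 12
Reactants: 17 tetracyclic lactone
Product: 18 N-methoxy-N-methylfuran-3-carboxamide with free 10β-hydroxyl
Conditions: MeNH(OMe)·HCl, i-PrMgCl, THF, −20 → 0 °C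
Reagents that add atoms: N,O-dimethylhydroxylamine hydrochloride, CNOC.Cl
Why: Aminolysis of the lactone by the chloromagnesium amide (Weinreb amide formation) opens the furoate under basic conditions, so the tertiary allylic C10–O bond is not ionised.

Step 13
Reactants: 18 hydroxy Weinreb amide
Product: 19 10β-triethylsilyl ether of 18
Conditions: Et3SiOTf, 2,6-lutidine, CH2Cl2, 0 °C → rt
Reagents that add atoms: triethylsilyl trifluoromethanesulfonate, CC[Si](CC)(CC)OS(=O)(=O)C(F)(F)F
Why: Silylation of the hindered tertiary alcohol with the silyl triflate installs the group that later keeps the C10 oxygen from capturing the ketene.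

Step 14
Reactants: 19 silylated Weinreb amide; 20 tert-butyl acetate
Product: 22 tert-butyl β-keto ester bearing four triethylsilyl ethers (C7; C10; C18; C19), via lithium tert-butyl acetate enolate 21 (not isolated)
Conditions: 20, LiN(i-Pr)2, THF, −78 °C; then 19, −78 → −20 °C
Reagents that add atoms: none
Why: Claisen-type acylation of the ester enolate by the Weinreb amide proceeds through a stable chelated tetrahedral intermediate and should give the β-keto ester without over-addition.

Step 15
Reactants: 22 tetrasilylated β-keto ester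
Product: 23 triol (7α-OH; C18-OH; C19-OH) retaining the 10β-silyl ether
Conditions: PPTS, MeOH–CH2Cl2, 0 °C
Reagents that add atoms: none
Why: Acid-catalysed methanolysis removes the two primary and the secondary allylic triethylsilyl ethers far faster than the tertiary C10 ether flanked by two fully substituted carbons, which should be retained.

Step 16
Reactants: 23 triol
Product: 26 key-step precursor (α-alkylidene γ-lactone closed; free 7α-hydroxyl; 10β-silyl ether; furyl tert-butyl β-keto ester on C1), via hydroxy enal 24 (not isolated), via lactol 25 (not isolated)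
Conditions: TEMPO (cat.), PhI(OAc)2, CH2Cl2, rt
Reagents that add atoms: none
Why: Oxoammonium oxidation (oxidative lactonisation of a 1,4-diol) should take the primary allylic C18 alcohol in preference to the neopentyl C19 and secondary C7 alcohols, the enal being trapped by the C19 hydroxyl as a lactol that is oxidised on to the lactone.

Step 17
Reactants: 26 key-step precursor
Product: 30 pentacycle with ring C closed (C7=C8 alkene; C9 quaternary with C20 β and C11 α; 10β-silyl ether), via acylketene 27 (not isolated), via macrolactone 28 (not isolated), via keto acid 29 (not isolated)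
Conditions: xylenes (1 mM, slow addition), 140 °C
Reagents that add atoms: none
Why: Proposed new method: thermolysis of the tert-butyl β-keto ester expels tert-butanol to give acylketene 27, the C7α hydroxyl adds to it to form the eleven-membered β-keto lactone 28, the ester enol of 28 and the C8=C9 alkene then make up the six-atom array C11=C(OH)–O–C7–C8=C9 of a Carroll [3,3] rearrangement, and the β-keto acid 29 so formed loses CO2. Each stage has precedent (acylketene lactonisation from tert-butyl β-keto esters or dioxinones, the thermal Carroll rearrangement of allyl β-keto esters, Ireland–Claisen ring contraction of macrolactones), but the cascade across a cyclohexene is untested. Ring C is closed as a seven-membered carbocycle by transannular [3,3] ring contraction of the eleven-membered lactone, C11–C9 forming as C7–O breaks and the alkene moving to C7=C8. The new quaternary centre C9 is controlled by suprafacial transfer from the α-oriented C7 oxygen, and the tether through C1 on the α face of C10 allows only the cis ring fusion, so C11 enters α and C20 remains β. The step needs capture of the ketene by the C7 hydroxyl alone, which the triethylsilyl ether on the tertiary C10 hydroxyl secures, and ring closure in preference to oligomerisation, which slow addition at 1 mM secures.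

Step 18
Reactants: 30 pentacyclic silyl ether
Product: 31 pentacyclic 10β-alcohol
Conditions: Bu4NF, THF, 0 °C → rt
Reagents that add atoms: none
Why: Fluoride-mediated desilylation frees the 10β-hydroxyl, which is needed as the directing group in step 19.

Step 19
Reactants: 31 homoallylic alcohol
Product: 32 7β,8β-epoxide
Conditions: VO(acac)2 (cat.), t-BuOOH, CH2Cl2, 0 °C → rt
Reagents that add atoms: tert-butyl hydroperoxide, CC(C)(C)OO
Why: Vanadium-catalysed hydroxyl-directed epoxidation of the homoallylic alcohol should deliver oxygen to C7=C8 from the β face, syn to the 10β-hydroxyl, and leave the electron-poor C3=C4 alkene and the acylfuran untouched.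

Step 20
Reactants: 32 epoxide
Product: 33 C7 ketone (8β-methyl; 8α-H)
Conditions: BF3·OEt2, CH2Cl2, −78 °C
Reagents that add atoms: none
Why: Meinwald rearrangement, with Lewis acid opening at tertiary C8 and a 1,2-hydride shift from C7, gives the C7 ketone; the hydride arrives on the α face of C8, anti to the departing β oxygen, so C17 is β, which is also the equatorial position should C8 enolise.

Step 21
Reactants: 33 C7 ketone
Product: 34 7β-alcohol
Conditions: NaBH4, MeOH, −40 °C
Reagents that add atoms: none
Why: Borohydride reduces the saturated cyclohexanone chemoselectively beside the less electrophilic 3-acylfuran ketone and the lactone, and hydride should attack C7 from the α face because the β face is screened by the syn-axial C19 and C20 groups.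

Step 22
Reactants: 34 7β-alcohol
Product: 35 target CNP0329797.1
Conditions: Ac2O, DMAP, pyridine, rt
Reagents that add atoms: acetic anhydride, CC(=O)OC(C)=O
Why: DMAP-catalysed acetylation of the secondary 7β-alcohol; the tertiary C10 hydroxyl, flanked by fully substituted carbons, should not react.

Compound list
1 | (R)-carvone | CC1=CC[C@H](CC1=O)C(C)=C | starting material
2 | (5R)-1,2-dimethyl-5-(prop-1-en-2-yl)cyclohex-2-en-1-ol (C1 epimers) | CC1=CC[C@H](CC1(C)O)C(C)=C | intermediate
3 | (5S)-2,3-dimethyl-5-(prop-1-en-2-yl)cyclohex-2-en-1-one | CC1=C(C)C[C@@H](CC1=O)C(C)=C | intermediate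
4 | (1S,5S)-2,3-dimethyl-5-(prop-1-en-2-yl)cyclohex-2-en-1-ol (7α-OH cis to isopropenyl) | CC1=C(C)C[C@@H](C[C@@H]1O)C(C)=C | intermediate
5 | 7α-triethylsilyl ether of 4 | CC1=C(C)C[C@@H](C[C@@H]1O[Si](CC)(CC)CC)C(C)=C | intermediate
6 | ring B enone, C10 ketone, 7α-OSiEt3 | CC1=C(C)C(=O)[C@@H](C[C@@H]1O[Si](CC)(CC)CC)C(C)=C | intermediate
7 | lithium enolate of 6 (C5=C10) | CC1=C(C)C(O[Li])=C(C[C@@H]1O[Si](CC)(CC)CC)C(C)=C | intermediate (not isolated)
8 | 5β-hydroxymethyl ketone (C19-OH) | CC1=C(C)C(=O)[C@@](CO)(C[C@@H]1O[Si](CC)(CC)CC)C(C)=C | intermediate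
9 | C18/C19 diol | CC1=C(C)C(=O)[C@@](CO)(C[C@@H]1O[Si](CC)(CC)CC)C(=C)CO | intermediate
10 | tris(triethylsilyl) ether ketone | CC1=C(C)C(=O)[C@@](CO[Si](CC)(CC)CC)(C[C@@H]1O[Si](CC)(CC)CC)C(=C)CO[Si](CC)(CC)CC | intermediate
11 | methyl 2-methylfuran-3-carboxylate | Cc1occc1C(=O)OC | starting material
12 | methyl 2-(lithiomethyl)furan-3-carboxylate | [Li]Cc1occc1C(=O)OC | intermediate (not isolated)
13 | lithium alkoxide adduct at C10 | CC1=C(C)[C@](O[Li])(Cc2occc2C(=O)OC)[C@@](CO[Si](CC)(CC)CC)(C[C@@H]1O[Si](CC)(CC)CC)C(=C)CO[Si](CC)(CC)CC | intermediate (not isolated)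
14 | spiro furo[3,2-c]pyran-4-one δ-lactone | CC1=C(C)[C@@]2(OC(=O)c3ccoc3C2)[C@@](CO[Si](CC)(CC)CC)(C[C@@H]1O[Si](CC)(CC)CC)C(=C)CO[Si](CC)(CC)CC | intermediate
15 | lithium dienolate of 14 | CC1=C(C)[C@@]2(OC(O[Li])=C3C=COC3=C2)[C@@](CO[Si](CC)(CC)CC)(C[C@@H]1O[Si](CC)(CC)CC)C(=C)CO[Si](CC)(CC)CC | intermediate (not isolated)
16 | C1-allyl lactone | CC1=C(C)[C@@]2(OC(=O)c3ccoc3[C@@H]2CC=C)[C@@](CO[Si](CC)(CC)CC)(C[C@@H]1O[Si](CC)(CC)CC)C(=C)CO[Si](CC)(CC)CC | intermediate
17 | tetracyclic lactone, ring A closed | CC1=C(C)[C@]23OC(=O)c4ccoc4[C@@H]2CC=C(CO[Si](CC)(CC)CC)[C@]3(CO[Si](CC)(CC)CC)C[C@@H]1O[Si](CC)(CC)CC | intermediate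
18 | Weinreb amide with free 10β-OH | CC1=C(C)[C@]2(O)[C@H](c3occc3C(=O)N(C)OC)CC=C(CO[Si](CC)(CC)CC)[C@]2(CO[Si](CC)(CC)CC)C[C@@H]1O[Si](CC)(CC)CC | intermediate
19 | 10β-triethylsilyl ether of 18 | CC1=C(C)[C@]2(O[Si](CC)(CC)CC)[C@H](c3occc3C(=O)N(C)OC)CC=C(CO[Si](CC)(CC)CC)[C@]2(CO[Si](CC)(CC)CC)C[C@@H]1O[Si](CC)(CC)CC | intermediate
20 | tert-butyl acetate | CC(=O)OC(C)(C)C | starting material
21 | lithium enolate of tert-butyl acetate | [Li]OC(=C)OC(C)(C)C | intermediate (not isolated)
22 | tetrasilylated tert-butyl β-keto ester | CC1=C(C)[C@]2(O[Si](CC)(CC)CC)[C@H](c3occc3C(=O)CC(=O)OC(C)(C)C)CC=C(CO[Si](CC)(CC)CC)[C@]2(CO[Si](CC)(CC)CC)C[C@@H]1O[Si](CC)(CC)CC | intermediate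
23 | triol with 10β-OSiEt3 | CC1=C(C)[C@]2(O[Si](CC)(CC)CC)[C@H](c3occc3C(=O)CC(=O)OC(C)(C)C)CC=C(CO)[C@]2(CO)C[C@@H]1O | intermediate
24 | C18 hydroxy enal | CC1=C(C)[C@]2(O[Si](CC)(CC)CC)[C@H](c3occc3C(=O)CC(=O)OC(C)(C)C)CC=C(C=O)[C@]2(CO)C[C@@H]1O | intermediate (not isolated)
25 | C18 lactol | CC1=C(C)[C@]2(O[Si](CC)(CC)CC)[C@H](c3occc3C(=O)CC(=O)OC(C)(C)C)CC=C4C(O)OC[C@@]24C[C@@H]1O | intermediate (not isolated)
26 | key-step precursor (C7-epi allylic alcohol with furyl β-keto ester) | O[C@H]1C[C@@]23COC(=O)C2=CC[C@@H](c2occc2C(=O)CC(=O)OC(C)(C)C)[C@@]3(O[Si](CC)(CC)CC)C(C)=C1C | intermediate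
27 | acylketene | O[C@H]1C[C@@]23COC(=O)C2=CC[C@@H](c2occc2C(=O)C=C=O)[C@@]3(O[Si](CC)(CC)CC)C(C)=C1C | intermediate (not isolated)
28 | eleven-membered β-keto lactone | O4[C@H]1C[C@@]23COC(=O)C2=CC[C@@H](c2occc2C(=O)CC4=O)[C@@]3(O[Si](CC)(CC)CC)C(C)=C1C | intermediate (not isolated)
29 | β-keto acid after [3,3] shift | CC1=CC[C@@]23COC(=O)C2=CC[C@H]2c4occc4C(=O)C(C(O)=O)[C@]1(C)[C@]23O[Si](CC)(CC)CC | intermediate (not isolated)
30 | pentacyclic C7=C8 alkene, ring C closed | CC1=CC[C@@]23COC(=O)C2=CC[C@H]2c4occc4C(=O)C[C@]1(C)[C@]23O[Si](CC)(CC)CC | intermediate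
31 | pentacyclic 10β-alcohol | CC1=CC[C@@]23COC(=O)C2=CC[C@H]2c4occc4C(=O)C[C@]1(C)[C@]23O | intermediate
32 | 7β,8β-epoxide | C[C@]15O[C@@H]5C[C@@]23COC(=O)C2=CC[C@H]2c4occc4C(=O)C[C@]1(C)[C@]23O | intermediate
33 | C7 ketone, 8β-methyl | C[C@@H]1C(=O)C[C@@]23COC(=O)C2=CC[C@H]2c4occc4C(=O)C[C@]1(C)[C@]23O | intermediate
34 | 7β-alcohol | C[C@@H]1[C@H](O)C[C@@]23COC(=O)C2=CC[C@H]2c4occc4C(=O)C[C@]1(C)[C@]23O | intermediate
35 | CNP0329797.1 | CC(=O)O[C@@H]1C[C@@]23COC(=O)C2=CC[C@H]2c4occc4C(=O)C[C@@](C)([C@@H]1C)[C@]23O | target

Total step count: 22. Longest linear sequence: 22 steps from (R)-carvone (11 and 20 are bought and enter directly).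

Steps most likely to fail

Step 17. The acylketene may be captured between molecules, or the allylic ester may eliminate or ionise faster than the [3,3] shift, which has to build a quaternary carbon between two fully substituted neighbours. The fallback uses known chemistry, sets out from 26 and returns at 33. MnO2 in CH2Cl2 oxidises the C7 allylic alcohol to the C7 enone F1. Cs2CO3 in MeCN then promotes intramolecular Michael addition of the β-keto ester carbon C11 to the enone β-carbon C9 (7-exo-trig), giving the ring C keto ester F2; the α tether enforces the cis fusion and C8 is set by thermodynamic protonation. CF3CO2H in CH2Cl2 followed by warming in PhMe cleaves the tert-butyl ester and the silyl ether and decarboxylates, giving 33 directly, so steps 18 to 20 are not needed.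

Step 5. Oxidation may occur at the wrong allylic position (the silyloxy-bearing C7–H, a methyl group or the isopropenyl unit) or run on to over-oxidised products. The fallback sets out from 5 and returns at 6. SeO2 (cat.) with t-BuOOH hydroxylates by the ene/[2,3] pathway, which prefers ring CH2 over CH3 and CH and the more electron-rich tetrasubstituted alkene, and should give the C10 allylic alcohol F3. MnO2 then oxidises F3 to 6.

Step 9. The stabilised dienolate may add reversibly or not at all to the crowded C10 carbonyl, or attack from the β face. The fallback sets out from 11 (with ketone 10) and returns at 14. LiOH hydrolysis of 11 gives 2-methylfuran-3-carboxylic acid F4. Its dianion (two equivalents of LiN(i-Pr)2), a harder and more reactive lateral carbanion, adds to 10 and gives after work-up the hydroxy acid F5. Carbodiimide lactonisation (EDC·HCl, DMAP) of F5 gives 14.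

Further compounds
F1 | step 17 | C7 enone from 26 | O=C1C[C@@]23COC(=O)C2=CC[C@@H](c2occc2C(=O)CC(=O)OC(C)(C)C)[C@@]3(O[Si](CC)(CC)CC)C(C)=C1C
F2 | step 17 | ring C Michael adduct (C11 tert-butyl ester, C7 ketone, 10β-OSiEt3) | C[C@@H]1C(=O)C[C@@]23COC(=O)C2=CC[C@H]2c4occc4C(=O)C(C(=O)OC(C)(C)C)[C@]1(C)[C@]23O[Si](CC)(CC)CC
F3 | step 5 | C10 allylic alcohol from 5 | CC1=C(C)C(O)[C@@H](C[C@@H]1O[Si](CC)(CC)CC)C(C)=C
F4 | step 9 | 2-methylfuran-3-carboxylic acid | Cc1occc1C(O)=O
F5 | step 9 | C10 hydroxy acid | CC1=C(C)[C@](O)(Cc2occc2C(O)=O)[C@@](CO[Si](CC)(CC)CC)(C[C@@H]1O[Si](CC)(CC)CC)C(=C)CO[Si](CC)(CC)CC
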